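## Retrosynthetic overview

1. Target 14 ⇐ ketone 12: the C12′ carbinol comes from a reagent-controlled (CBS) reduction, with the phenol unmasked in the same flask.
2. Ketone 12 ⇐ C9′–C10′ bond: a ketone homoenolate (cyclopropanol 4, opened by Et2Zn) attacks dienyl phosphate 9 in an enantioselective copper-catalysed SN2′ reaction. This one step joins the two halves and creates the C9′ quaternary stereocentre.
3. Cyclopropanol 4 ⇐ (S)-bakuchiol 1 + ethyl 2-bromoisobutyrate 2 (aryl tert-alkyl ether), then Kulinkovich cyclopropanation.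
4. Phosphate 9 ⇐ aldehyde 5 + C5 phosphonate 6 (Horner–Wadsworth–Emmons), ester reduction, phosphorylation.
5. Rings: no ring of the target is built (both arenes are bought). The only ring made is the cyclopropanol (step 2), which is opened again in step 6.

Assumption: (S)-(+)-bakuchiol (≥98 %, sold in bulk as a cosmetic ingredient) is taken as a cheap commercial starting material; locants 9′, 12′ and 13′ follow bakuchiol numbering in the oxidised half.

Abbreviations: BakAr = 4-[(1E,3S)-3-ethenyl-3,7-dimethylocta-1,6-dien-1-yl]phenyl (the aryl group of 1); TBS = tert-butyldimethylsilyl.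

## Route

Step 1
Reactants: 1 (S)-(+)-bakuchiol; 2 ethyl 2-bromo-2-methylpropanoate
Product: 3 ethyl 2-(BakAr-oxy)-2-methylpropanoate
Conditions: Cs2CO3 (2 equiv), 2 (2.5 equiv), DMF, 60 °C
Reagents that add atoms: none
Why: Williamson-type O-alkylation of the phenoxide with a tertiary α-bromo ester (the fibrate ether synthesis) installs the ArO–C(CH3)2 unit; excess 2 offsets elimination to methacrylate, and the bakuchiol stereocentre is untouched.

Step 2
Reactants: 3 ethyl 2-(BakAr-oxy)-2-methylpropanoate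
Product: 4 1-[2-(BakAr-oxy)propan-2-yl]cyclopropan-1-ol
Conditions: EtMgBr (3 equiv, slow addition), Ti(OiPr)4 (0.3 equiv), THF/Et2O, 0 °C → rt
Reagents that add atoms: ethylmagnesium bromide CC[Mg]Br
Why: Kulinkovich cyclopropanation: the titanacyclopropane formed from EtMgBr and Ti(OiPr)4 acts as a 1,2-dicarbanion towards the ester and gives the cyclopropanol, while the hindered vinyl group on the quaternary carbon is a poor partner for alkene exchange on titanium.

Step 3
Reactants: 5 4-(tert-butyldimethylsilyloxy)benzaldehyde; 6 triethyl 3-methyl-4-phosphonocrotonate (E/Z mixture as sold)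
Product: 7 ethyl (2E,4E)-5-[4-(TBS-oxy)phenyl]-3-methylpenta-2,4-dienoate
Conditions: LiN(SiMe3)2 (1.1 equiv), THF, −78 → 0 °C
Reagents that add atoms: none
Why: Vinylogous Horner–Wadsworth–Emmons olefination: the phosphonate anion equilibrates to the extended (2E) form and gives the (4E)-styrene with the aryl aldehyde; the minor (2Z) isomer is removed after step 4.

Step 4
Reactants: 7 ethyl (2E,4E)-5-[4-(TBS-oxy)phenyl]-3-methylpenta-2,4-dienoate
Product: 8 (2E,4E)-5-[4-(TBS-oxy)phenyl]-3-methylpenta-2,4-dien-1-ol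
Conditions: iBu2AlH (2.5 equiv), CH2Cl2, −78 °C
Reagents that add atoms: none
Why: 1,2-Reduction of the conjugated ester by iBu2AlH gives the allylic alcohol without touching the diene or the aryl silyl ether; the isomerically pure (2E,4E)-dienol is obtained by chromatography or crystallisation.

Step 5
Reactants: 8 (2E,4E)-5-[4-(TBS-oxy)phenyl]-3-methylpenta-2,4-dien-1-ol
Product: 9 (2E,4E)-5-[4-(TBS-oxy)phenyl]-3-methylpenta-2,4-dien-1-yl diethyl phosphate
Conditions: ClP(O)(OEt)2 (1.3 equiv), Et3N, 4-(dimethylamino)pyridine (10 mol%), CH2Cl2, −20 → 0 °C; quick filtration through Et3N-deactivated silica, used the same day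
Reagents that add atoms: diethyl chlorophosphate CCOP(=O)(Cl)OCC
Why: O-Phosphorylation under nucleophilic catalysis turns the primary allylic alcohol into the leaving group needed for copper-catalysed SN2′ substitution; cold, base-buffered handling avoids ionisation of this electron-rich dienyl phosphate.

Step 6
Reactants: 4 1-[2-(BakAr-oxy)propan-2-yl]cyclopropan-1-ol (1.3 equiv); 9 (2E,4E)-5-[4-(TBS-oxy)phenyl]-3-methylpenta-2,4-dien-1-yl diethyl phosphate (1.0 equiv)
Product: 12 (6S,7E)-2-(BakAr-oxy)-8-[4-(TBS-oxy)phenyl]-6-ethenyl-2,6-dimethyloct-7-en-3-one, via ethylzinc cyclopropoxide 10 (not isolated), via zinc homoenolate 11 (not isolated)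
Conditions: Et2Zn (1.1 equiv per 4), THF, 0 °C, 20 min; then (CuOTf)2·C6H6 (5 mol%), 2-[(4S,5S)-4,5-diphenyl-3-(2,4,6-trimethylphenyl)-4,5-dihydroimidazol-3-ium-1-yl]benzenesulfonate (11 mol%), 9, THF, −30 → 0 °C
Reagents that add atoms: diethylzinc CC[Zn]CC (its ethylzinc unit is present in 10 and 11 only)
Why: Proposed new method: Et2Zn deprotonates 4 to the ethylzinc cyclopropoxide 10, whose strain-driven β-carbon elimination gives the β-metallo ketone 11 (a ketone homoenolate, so the normally electrophilic β-carbon is the nucleophile); alkyl transfer to the sulfonate-bridged chiral NHC–copper centre, anti-SN2′ oxidative addition at C3 of 9 to a trivalent copper σ-allyl and fast reductive elimination form the C9′–C10′ bond, with the NHC selecting the C3 Re face of the (2E)-alkene to give the 9′S quaternary centre; the closest known reactions are the racemic copper-mediated SN2′ allylation of cyclopropanol-derived zinc homoenolates and the NHC–copper-catalysed enantioselective SN2′ alkylation of γ,γ-disubstituted allylic phosphates with dialkylzincs to give all-carbon quaternary centres.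

Step 7
Reactants: 12 (6S,7E)-2-(BakAr-oxy)-8-[4-(TBS-oxy)phenyl]-6-ethenyl-2,6-dimethyloct-7-en-3-one
Product: 14 (12′S)-bisbakuchiol C, via silyl ether 13 (not isolated)
Conditions: (R)-1-methyl-3,3-diphenyltetrahydro-1H,3H-pyrrolo[1,2-c][1,3,2]oxazaborole [(R)-Me-CBS, 0.3 equiv], catecholborane (2 equiv), toluene, −78 → −30 °C; then MeOH/THF, 2 M aq NaOH, rt
Reagents that add atoms: none
Why: Corey–Bakshi–Shibata reduction: the ketone binds the (R)-oxazaborolidine with the bulky C(CH3)2OAr group away from the catalyst, so hydride from catecholborane (which does not hydroborate the alkenes at this temperature) gives the 12′S carbinol, and the basic methanolic work-up then hydrolyses the borate and the aryl silyl ether of 13 in the same flask.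

## Compound list

1 | (S)-(+)-bakuchiol, 4-[(1E,3S)-3-ethenyl-3,7-dimethylocta-1,6-dien-1-yl]phenol | C=C[C@@](C)(/C=C/c1ccc(O)cc1)CCC=C(C)C | starting material
2 | ethyl 2-bromo-2-methylpropanoate | CCOC(=O)C(C)(C)Br | starting material
3 | ethyl 2-(BakAr-oxy)-2-methylpropanoate | C=C[C@@](C)(/C=C/c1ccc(OC(C)(C)C(=O)OCC)cc1)CCC=C(C)C | intermediate
4 | 1-[2-(BakAr-oxy)propan-2-yl]cyclopropan-1-ol | C=C[C@@](C)(/C=C/c1ccc(OC(C)(C)C2(O)CC2)cc1)CCC=C(C)C | intermediate
5 | 4-(tert-butyldimethylsilyloxy)benzaldehyde | O=Cc1ccc(O[Si](C)(C)C(C)(C)C)cc1 | starting material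
6 | triethyl 3-methyl-4-phosphonocrotonate [ethyl 4-(diethoxyphosphoryl)-3-methylbut-2-enoate, E/Z mixture] | CCOC(=O)C=C(C)CP(=O)(OCC)OCC | starting material
7 | ethyl (2E,4E)-5-[4-(TBS-oxy)phenyl]-3-methylpenta-2,4-dienoate | CCOC(=O)/C=C(\C)/C=C/c1ccc(O[Si](C)(C)C(C)(C)C)cc1 | intermediate
8 | (2E,4E)-5-[4-(TBS-oxy)phenyl]-3-methylpenta-2,4-dien-1-ol | OC/C=C(\C)/C=C/c1ccc(O[Si](C)(C)C(C)(C)C)cc1 | intermediate
9 | (2E,4E)-5-[4-(TBS-oxy)phenyl]-3-methylpenta-2,4-dien-1-yl diethyl phosphate | CCOP(=O)(OCC)OC/C=C(\C)/C=C/c1ccc(O[Si](C)(C)C(C)(C)C)cc1 | intermediate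
10 | ethylzinc 1-[2-(BakAr-oxy)propan-2-yl]cyclopropan-1-olate | C=C[C@@](C)(/C=C/c1ccc(OC(C)(C)C2(O[Zn]CC)CC2)cc1)CCC=C(C)C | intermediate (not isolated)
11 | ethyl[4-(BakAr-oxy)-4-methyl-3-oxopentyl]zinc (zinc homoenolate) | C=C[C@@](C)(/C=C/c1ccc(OC(C)(C)C(=O)CC[Zn]CC)cc1)CCC=C(C)C | intermediate (not isolated)
12 | (6S,7E)-2-(BakAr-oxy)-8-[4-(TBS-oxy)phenyl]-6-ethenyl-2,6-dimethyloct-7-en-3-one | C=C[C@@](C)(/C=C/c1ccc(OC(C)(C)C(=O)CC[C@@](C)(C=C)/C=C/c2ccc(O[Si](C)(C)C(C)(C)C)cc2)cc1)CCC=C(C)C | intermediate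
13 | (3S,6S,7E)-2-(BakAr-oxy)-8-[4-(TBS-oxy)phenyl]-6-ethenyl-2,6-dimethyloct-7-en-3-ol | C=C[C@@](C)(/C=C/c1ccc(OC(C)(C)[C@@H](O)CC[C@@](C)(C=C)/C=C/c2ccc(O[Si](C)(C)C(C)(C)C)cc2)cc1)CCC=C(C)C | intermediate (not isolated)
14 | (12′S)-bisbakuchiol C, 4-[(1E,3S,6S)-7-(BakAr-oxy)-3-ethenyl-6-hydroxy-3,7-dimethyloct-1-en-1-yl]phenol | C=C[C@@](C)(/C=C/c1ccc(OC(C)(C)[C@@H](O)CC[C@@](C)(C=C)/C=C/c2ccc(O)cc2)cc1)CCC=C(C)C | target

## Summary

Total steps: 7. Longest linear sequence: 5 steps (5 → 7 → 8 → 9 → 12 → 14; the bakuchiol branch 1 → 3 → 4 → 12 → 14 is 4 steps).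

The three steps most likely to fail:

**Step 6 (homoenolate SN2′).** The enantioselective version is not established and the facial sense must be checked (the (4R,5R) ligand is used if the sense is reversed). The electron-rich dienyl phosphate may also ionise or be attacked at C5 or C1, and ethyl may transfer from zinc in place of the homoenolate. The fallback sets out from 4 and comes back to the route at 12. It keeps the homoenolate C9′–C10′ bond construction but moves the stereo-defining event to an alkyl-substituted phosphate and an alkenyl nucleophile. Cyclopropanol 4 is ring-opened and cross-coupled with (E)-3-iodobut-2-en-1-ol (Pd(OAc)2, 2-dicyclohexylphosphino-2′,4′,6′-triisopropylbiphenyl, Cs2CO3, toluene, 80 °C) to give (6E)-2-(BakAr-oxy)-8-hydroxy-2,6-dimethyloct-6-en-3-one F1. Phosphorylation (ClP(O)(OEt)2, pyridine) gives (2E)-7-(BakAr-oxy)-3,7-dimethyl-6-oxooct-2-en-1-yl diethyl phosphate F2. The quaternary centre is then set by NHC–copper-catalysed enantioselective SN2′ substitution of F2 (CuCl, the (4R,5R) enantiomer of the step 6 imidazolinium sulfonate, NaOMe, THF) with (E)-2-[4-(TBS-oxy)phenyl]ethenylboronic acid pinacol ester F3, itself made from 4-(TBS-oxy)phenylacetylene and pinacolborane. This delivers 12 with no dienyl cation possible, and steps 3–5 are then not needed.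

**Step 2 (Kulinkovich reaction).** The ester is hindered (α,α-disubstituted, α-aryloxy) and the substrate carries alkenes that could exchange on titanium. The fallback sets out from 3 and comes back at 12, generating the same homoenolate from a β-iodo ketone instead of a cyclopropanol. Ester 3 is converted (MeNH(OMe)·HCl, iPrMgCl, THF) into 2-(BakAr-oxy)-N-methoxy-N,2-dimethylpropanamide F4. Vinylmagnesium bromide gives 4-(BakAr-oxy)-4-methylpent-1-en-3-one F5. Conjugate addition of HI (NaI, Me3SiCl, MeCN, −20 °C, then water) gives 4-(BakAr-oxy)-1-iodo-4-methylpentan-3-one F6; the α-keto position keeps the tertiary aryl ether from ionising. Zinc insertion (Zn dust, LiCl, THF) gives [4-(BakAr-oxy)-4-methyl-3-oxopentyl]zinc iodide F7, which is used directly with 9 under the copper/NHC conditions of step 6 to give 12.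

**Step 7 (CBS reduction).** Catecholborane may reduce this hindered α-aryloxy ketone slowly, more forcing borane sources risk hydroboration of the vinyl groups, and the remote stereocentres give no help if selectivity is modest. The fallback sets out from 12 and comes back at 14, replacing reagent control by a covalent resolution. NaBH4 (MeOH, 0 °C) gives 13 together with its epimer (3R,6S,7E)-2-(BakAr-oxy)-8-[4-(TBS-oxy)phenyl]-6-ethenyl-2,6-dimethyloct-7-en-3-ol F8. Esterification of the mixture with (S)-O-methylmandelic acid (N,N′-dicyclohexylcarbodiimide, 4-(dimethylamino)pyridine, CH2Cl2) gives the (S)-O-methylmandelate of 13 F9 and the (S)-O-methylmandelate of the epimer F10. These differ at a centre next to the auxiliary and are separated by chromatography. KOH/MeOH then cleaves both the ester and the aryl silyl ether of F9 to give 14.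

Further compounds
F1 | step 6 | (6E)-2-(BakAr-oxy)-8-hydroxy-2,6-dimethyloct-6-en-3-one | C=C[C@@](C)(/C=C/c1ccc(OC(C)(C)C(=O)CC/C(C)=C/CO)cc1)CCC=C(C)C
F2 | step 6 | (2E)-7-(BakAr-oxy)-3,7-dimethyl-6-oxooct-2-en-1-yl diethyl phosphate | C=C[C@@](C)(/C=C/c1ccc(OC(C)(C)C(=O)CC/C(C)=C/COP(=O)(OCC)OCC)cc1)CCC=C(C)C
F3 | step 6 | (E)-2-[4-(TBS-oxy)phenyl]ethenylboronic acid pinacol ester | CC(C)(C)[Si](C)(C)Oc1ccc(/C=C/B2OC(C)(C)C(C)(C)O2)cc1
F4 | step 2 | 2-(BakAr-oxy)-N-methoxy-N,2-dimethylpropanamide | C=C[C@@](C)(/C=C/c1ccc(OC(C)(C)C(=O)N(C)OC)cc1)CCC=C(C)C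
F5 | step 2 | 4-(BakAr-oxy)-4-methylpent-1-en-3-one | C=C[C@@](C)(/C=C/c1ccc(OC(C)(C)C(=O)C=C)cc1)CCC=C(C)C
F6 | step 2 | 4-(BakAr-oxy)-1-iodo-4-methylpentan-3-one | C=C[C@@](C)(/C=C/c1ccc(OC(C)(C)C(=O)CCI)cc1)CCC=C(C)C
F7 | step 2 | [4-(BakAr-oxy)-4-methyl-3-oxopentyl]zinc iodide | C=C[C@@](C)(/C=C/c1ccc(OC(C)(C)C(=O)CC[Zn]I)cc1)CCC=C(C)C
F8 | step 7 | (3R,6S,7E)-2-(BakAr-oxy)-8-[4-(TBS-oxy)phenyl]-6-ethenyl-2,6-dimethyloct-7-en-3-ol | C=C[C@@](C)(/C=C/c1ccc(OC(C)(C)[C@H](O)CC[C@@](C)(C=C)/C=C/c2ccc(O[Si](C)(C)C(C)(C)C)cc2)cc1)CCC=C(C)C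
F9 | step 7 | (S)-O-methylmandelate of 13 | C=C[C@@](C)(/C=C/c1ccc(OC(C)(C)[C@@H](OC(=O)[C@@H](OC)c2ccccc2)CC[C@@](C)(C=C)/C=C/c2ccc(O[Si](C)(C)C(C)(C)C)cc2)cc1)CCC=C(C)C
F10 | step 7 | (S)-O-methylmandelate of F8 | C=C[C@@](C)(/C=C/c1ccc(OC(C)(C)[C@H](OC(=O)[C@@H](OC)c2ccccc2)CC[C@@](C)(C=C)/C=C/c2ccc(O[Si](C)(C)C(C)(C)C)cc2)cc1)CCC=C(C)C
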